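**Retrosynthetic overview**
- Feature: ring C (O1–C2–C3–C4–C4a–C8a) is joined to ring A through the C8a oxygen and the benzylic C4. It holds the only stereocentre, C2, between O1 and B-ring carbon C1′. O1–C2 and C3–C4 are therefore cut together, with a temporary formyl group on C3.
- This gives an A-ring salicylaldehyde and a B-ring (E)-cinnamaldehyde. An aminocatalytic oxa-Michael/aldol condensation joins them, closes ring C and sets C2. The C3-formyl group then marks C3=C4 for conjugate reduction and leaves as CO.
- B-ring enal: 6-bromoveratraldehyde already carries Br at the future C2′. A propargyl ether on O4′ closes the dimethylpyran ring at C3′ (Claisen/electrocyclisation). Stille prenylation at C2′ and Wittig extension follow.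
- A-ring aldehyde: 4-bromoresorcinol takes the 1,1-dimethylallyl group by γ-selective allylboronate coupling before any aldehyde is present. Selective desilylation and ortho-formylation follow.
- Ring order: rings A and B are bought, the dimethylpyran ring forms in step 4, and ring C forms in step 11.

Key step: step 11

Remark: flavan numbering is used (O1, C2–C4, C4a, C5–C8, C8a; B ring C1′–C6′) and TBS = tert-butyldimethylsilyl; the CIP label at C2 switches between (R) and (S) with the substituent on C3 while the spatial arrangement stays the same, and C3 of the 3-formylchroman is taken as a mixture of epimers, which does not matter because C3 ends as CH2.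

**Step 1**
Reactants: 1 2-bromo-4,5-dimethoxybenzaldehyde (6-bromoveratraldehyde)
Product: 2 2-bromo-4,5-dihydroxybenzaldehyde
Conditions: BBr3 (3 equiv), CH2Cl2, −78 °C to rt; then ice/H2O
Reagents that add atoms: none
Why: Lewis-acid cleavage of aryl methyl ethers with BBr3 should free both phenols without touching the aldehyde or the bromine, which is bought at the future C2′ because bromination of a 3-hydroxy-4-alkoxybenzaldehyde would go ortho to the free hydroxyl instead.

**Step 2**
Reactants: 2 2-bromo-4,5-dihydroxybenzaldehyde; 3 3-chloro-3-methylbut-1-yne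
Product: 4 2-bromo-5-hydroxy-4-[(2-methylbut-3-yn-2-yl)oxy]benzaldehyde
Conditions: DBU (1.1 equiv), CuCl2·2H2O (1 mol %), MeCN, 0 °C, Ar
Reagents that add atoms: none
Why: Copper-catalysed propargylic O-alkylation of a phenoxide: one equivalent of base ionises only the 4-OH, which is para to the formyl group and clearly the more acidic, so the tertiary propargyl unit should end up on the future O4′ and the 5-OH should stay free.

**Step 3**
Reactants: 4 2-bromo-5-hydroxy-4-[(2-methylbut-3-yn-2-yl)oxy]benzaldehyde
Product: 5 2-bromo-5-(TBS-oxy)-4-[(2-methylbut-3-yn-2-yl)oxy]benzaldehyde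
Conditions: TBSCl, imidazole, DMF, rt
Reagents that add atoms: tert-butyldimethylsilyl chloride, CC(C)(C)[Si](C)(C)Cl
Why: Imidazole-promoted silylation of the remaining phenol installs a fluoride-labile group that needs no acid for removal, which matters because the prenyl, 1,1-dimethylallyl and chromene units of the late intermediates are acid-sensitive.

**Step 4**
Reactants: 5 2-bromo-5-(TBS-oxy)-4-[(2-methylbut-3-yn-2-yl)oxy]benzaldehyde
Product: 8 5-bromo-8-(TBS-oxy)-2,2-dimethyl-2H-chromene-6-carbaldehyde, via allenylphenol 6 (not isolated), via ortho-quinone methide 7 (not isolated)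
Conditions: 1,2-dichlorobenzene, 180 °C, Ar
Reagents that add atoms: none
Why: Aromatic propargyl Claisen rearrangement to C3, the only free ortho carbon, then tautomerisation to 6, a 1,5-hydrogen shift to 7 and an oxa-6π electrocyclisation make up the standard thermal route from aryl 1,1-dimethylpropargyl ethers to 2,2-dimethyl-2H-chromenes and close the pyran ring between C3′ and O4′.

**Step 5**
Reactants: 8 5-bromo-8-(TBS-oxy)-2,2-dimethyl-2H-chromene-6-carbaldehyde; 9 tributyl(3-methylbut-2-en-1-yl)stannane
Product: 10 8-(TBS-oxy)-2,2-dimethyl-5-(3-methylbut-2-en-1-yl)-2H-chromene-6-carbaldehyde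
Conditions: Pd(PPh3)4 (10 mol %), DMF, 100 °C, Ar
Reagents that add atoms: none
Why: Stille coupling of an allylstannane with an aryl bromide activated by its ortho formyl group should transfer the prenyl group through its CH2 terminus under neutral conditions that spare aldehyde, silyl ether and chromene, whereas prenylboron or prenylzinc reagents would add to the aldehyde.

**Step 6**
Reactants: 10 8-(TBS-oxy)-2,2-dimethyl-5-(3-methylbut-2-en-1-yl)-2H-chromene-6-carbaldehyde
Product: 11 (E)-3-[8-(TBS-oxy)-2,2-dimethyl-5-(3-methylbut-2-en-1-yl)-2H-chromen-6-yl]prop-2-enal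
Conditions: Ph3P=CHCHO (1.5 equiv), toluene, 100 °C
Reagents that add atoms: (triphenylphosphoranylidene)acetaldehyde, O=CC=P(c1ccccc1)(c1ccccc1)c1ccccc1
Why: Wittig formylolefination with the stabilised ylide is E-selective and adds the two carbons that become C3 and the temporary formyl group, the old aldehyde carbon becoming C2.

**Step 7**
Reactants: 12 4-bromoresorcinol
Product: 13 4-bromo-1,3-bis(TBS-oxy)benzene
Conditions: TBSCl (2.4 equiv), imidazole, DMF, rt
Reagents that add atoms: tert-butyldimethylsilyl chloride, CC(C)(C)[Si](C)(C)Cl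
Why: Exhaustive imidazole-promoted silylation masks both phenols so that the bromide enters the coupling as a neutral, non-acidic partner.

**Step 8**
Reactants: 13 4-bromo-1,3-bis(TBS-oxy)benzene; 14 prenylboronic acid pinacol ester
Product: 15 2,4-bis(TBS-oxy)-1-(2-methylbut-3-en-2-yl)benzene
Conditions: 14 (1.5 equiv), Pd G3 precatalyst of a γ-selective biaryl monophosphine (3 mol %), aq K3PO4, MeCN, 70 °C
Reagents that add atoms: none
Why: γ-Selective Suzuki–Miyaura coupling of a 3,3-disubstituted allylboronate: SE2′ transmetalation places palladium on the tertiary allyl terminus and a ligand that makes reductive elimination faster than σ–π–σ isomerisation should give the 1,1-dimethylallyl arene, and the step is run before the formyl group exists because allylboronates add to aldehydes.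

**Step 9**
Reactants: 15 2,4-bis(TBS-oxy)-1-(2-methylbut-3-en-2-yl)benzene
Product: 16 3-(TBS-oxy)-4-(2-methylbut-3-en-2-yl)phenol
Conditions: K2CO3 (0.3 equiv), MeOH–THF, 0 °C to rt, stopped at monodesilylation
Reagents that add atoms: none
Why: Base-catalysed methanolysis of aryl silyl ethers is governed by access to silicon, so the open silyl ether para to the new quaternary carbon should cleave while the one ortho to it, shielded like that of a 2-tert-butylphenol, stays.

**Step 10**
Reactants: 16 3-(TBS-oxy)-4-(2-methylbut-3-en-2-yl)phenol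
Product: 17 4-(TBS-oxy)-2-hydroxy-5-(2-methylbut-3-en-2-yl)benzaldehyde
Conditions: MgCl2, Et3N, (CH2O)n, THF, reflux; then aq NH4Cl
Reagents that add atoms: paraformaldehyde (reacts as formaldehyde), C=O
Why: Casnati–Skattebøl ortho-formylation: the magnesium phenoxide delivers formaldehyde only ortho to the free OH and, of the two ortho carbons, to the open one para to the silyloxy group rather than the one wedged between the two oxygens, a second formaldehyde taking up the hydride.

**Step 11**
Reactants: 11 (E)-B-ring cinnamaldehyde; 17 4-(TBS-oxy)-2-hydroxy-5-(2-methylbut-3-en-2-yl)benzaldehyde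
Product: 19 (2R)-7-(TBS-oxy)-2-[8-(TBS-oxy)-2,2-dimethyl-5-(3-methylbut-2-en-1-yl)-2H-chromen-6-yl]-6-(2-methylbut-3-en-2-yl)-2H-chromene-3-carbaldehyde, via aldol adduct 18 (not isolated)
Conditions: (S)-α,α-diphenylprolinol trimethylsilyl ether (20 mol %), 2-nitrobenzoic acid (20 mol %), 4 Å MS, toluene, rt, dark
Reagents that add atoms: none
Why: The amine condenses with enal 11 to an E,s-trans iminium ion, the C8a–OH of 17 adds reversibly to its β-carbon (O1–C2), the enamine so formed attacks the neighbouring aryl aldehyde through C3 (C3–C4, aldol adduct 18, free or still bound to the amine), and loss of water with release of the catalyst gives the conjugated enal 19, which pulls the reversible first step forward. The closest known reaction type is the aminocatalytic domino oxa-Michael/aldol condensation of salicylaldehydes with cinnamaldehydes under diarylprolinol silyl ethers and a benzoic acid co-catalyst. Ring C closes in the aldol step in a 6-(enolexo)-exo-trig mode. C2 is controlled by the CPh2(OSiMe3) group of the (S)-catalyst, which covers one face of the planar iminium ion so that the phenol adds anti to it; this model leads to the arrangement called (2R) in 19, where the formyl-bearing C3 outranks C1′, and (2S) once C3 is CH2, and the (R)-catalyst is equally available should the sense have to be inverted. The step needs cross-selectivity between two aldehydes and between two phenol oxygens: only 11 can form an unsaturated iminium ion, 17 has no α-hydrogen and can only accept the enamine, and O7 is silylated so that only the hydroxyl next to the formyl group can add. Light is kept out and 19 is reduced at once, because electrocyclic opening of a 2-aryl-2H-chromene would scramble C2.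

**Step 12**
Reactants: 19 (2R)-2-aryl-2H-chromene-3-carbaldehyde
Product: 21 (2S)-7-(TBS-oxy)-2-[8-(TBS-oxy)-2,2-dimethyl-5-(3-methylbut-2-en-1-yl)-2H-chromen-6-yl]-6-(2-methylbut-3-en-2-yl)chromane-3-carbaldehyde (C3 epimers), via silyl enol ether 20 (not isolated)
Conditions: [(Ph3P)CuH]6 (5 mol %), PhMe2SiH (1.5 equiv), toluene, 0 °C to rt, dark; then AcOH–THF–H2O, 0 °C
Reagents that add atoms: dimethylphenylsilane, C[SiH](C)c1ccccc1 (its silyl group is held only in 20 and leaves on hydrolysis)
Why: Copper hydride conjugate reduction (1,4-hydrosilylation): the phosphine-ligated Cu–H delivers hydride to C4 of the only electron-poor alkene and leaves the prenyl, vinyl and dimethylchromene alkenes alone, and silyl transfer locks the enolate as 20 so that neither aryloxide loss from C2 (retro-oxa-Michael) nor over-reduction can follow before the mild acidic hydrolysis, C2 being untouched and the new C3 centre inconsequential.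

**Step 13**
Reactants: 21 (2S)-3-formylchroman (C3 epimers)
Product: 22 (2S)-kazinol H bis(TBS) ether
Conditions: RhCl(PPh3)3 (1.1 equiv), toluene, reflux, Ar
Reagents that add atoms: none
Why: Tsuji–Wilkinson decarbonylation: oxidative addition of the formyl C–H bond, CO extrusion and C–H reductive elimination from a coordinatively saturated alkyl hydride replace CHO by H under neutral conditions, so C3 becomes CH2, C2 keeps its configuration and, with no H2 present, the alkenes are not reduced.

**Step 14**
Reactants: 22 (2S)-kazinol H bis(TBS) ether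
Product: 23 kazinol H, (2S)
Conditions: TBAF (2.5 equiv), AcOH (2.5 equiv), THF, 0 °C to rt
Reagents that add atoms: none
Why: Fluoride-induced cleavage of both aryl silyl ethers, buffered with acetic acid so that neither free phenoxide nor strong acid meets the chromene, prenyl or 1,1-dimethylallyl groups, should release the target with C2 unchanged.

**Compound list**
1 | 2-bromo-4,5-dimethoxybenzaldehyde | O=Cc1cc(OC)c(OC)cc1Br | starting material
2 | 2-bromo-4,5-dihydroxybenzaldehyde | O=Cc1cc(O)c(O)cc1Br | intermediate
3 | 3-chloro-3-methylbut-1-yne | C#CC(C)(C)Cl | starting material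
4 | 2-bromo-5-hydroxy-4-[(2-methylbut-3-yn-2-yl)oxy]benzaldehyde | O=Cc1cc(O)c(OC(C)(C)C#C)cc1Br | intermediate
5 | 2-bromo-5-(TBS-oxy)-4-[(2-methylbut-3-yn-2-yl)oxy]benzaldehyde | O=Cc1cc(O[Si](C)(C)C(C)(C)C)c(OC(C)(C)C#C)cc1Br | intermediate
6 | 2-bromo-4-hydroxy-3-(3-methylbuta-1,2-dien-1-yl)-5-(TBS-oxy)benzaldehyde (allenylphenol) | O=Cc1cc(O[Si](C)(C)C(C)(C)C)c(O)c(C=C=C(C)C)c1Br | intermediate
7 | ortho-quinone methide from 6 (exocyclic 3-methylbut-2-enylidene at C3, C4 carbonyl) | O=CC1=C(Br)C(=CC=C(C)C)C(=O)C(O[Si](C)(C)C(C)(C)C)=C1 | intermediate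
8 | 5-bromo-8-(TBS-oxy)-2,2-dimethyl-2H-chromene-6-carbaldehyde | O=Cc1cc(O[Si](C)(C)C(C)(C)C)c2c(c1Br)C=CC(C)(C)O2 | intermediate
9 | tributyl(3-methylbut-2-en-1-yl)stannane | CC(C)=CC[Sn](CCCC)(CCCC)CCCC | starting material
10 | 8-(TBS-oxy)-2,2-dimethyl-5-(3-methylbut-2-en-1-yl)-2H-chromene-6-carbaldehyde | O=Cc1cc(O[Si](C)(C)C(C)(C)C)c2c(c1CC=C(C)C)C=CC(C)(C)O2 | intermediate
11 | (E)-3-[8-(TBS-oxy)-2,2-dimethyl-5-(3-methylbut-2-en-1-yl)-2H-chromen-6-yl]prop-2-enal | O=C/C=C/c1cc(O[Si](C)(C)C(C)(C)C)c2c(c1CC=C(C)C)C=CC(C)(C)O2 | intermediate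
12 | 4-bromoresorcinol | Oc1ccc(Br)c(O)c1 | starting material
13 | 4-bromo-1,3-bis(TBS-oxy)benzene | CC(C)(C)[Si](C)(C)Oc1ccc(Br)c(O[Si](C)(C)C(C)(C)C)c1 | intermediate
14 | prenylboronic acid pinacol ester | CC(C)=CCB1OC(C)(C)C(C)(C)O1 | starting material
15 | 2,4-bis(TBS-oxy)-1-(2-methylbut-3-en-2-yl)benzene | C=CC(C)(C)c1ccc(O[Si](C)(C)C(C)(C)C)cc1O[Si](C)(C)C(C)(C)C | intermediate
16 | 3-(TBS-oxy)-4-(2-methylbut-3-en-2-yl)phenol | C=CC(C)(C)c1ccc(O)cc1O[Si](C)(C)C(C)(C)C | intermediate
17 | 4-(TBS-oxy)-2-hydroxy-5-(2-methylbut-3-en-2-yl)benzaldehyde | C=CC(C)(C)c1cc(C=O)c(O)cc1O[Si](C)(C)C(C)(C)C | intermediate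
18 | (2S)-3-formyl-4-hydroxychroman aldol adduct (C3, C4 undefined) | C=CC(C)(C)c1cc2c(cc1O[Si](C)(C)C(C)(C)C)O[C@H](c1cc(O[Si](C)(C)C(C)(C)C)c3c(c1CC=C(C)C)C=CC(C)(C)O3)C(C=O)C2O | intermediate
19 | (2R)-2-aryl-7-(TBS-oxy)-6-(2-methylbut-3-en-2-yl)-2H-chromene-3-carbaldehyde (aryl = B-ring chromenyl unit of 11) | C=CC(C)(C)c1cc2c(cc1O[Si](C)(C)C(C)(C)C)O[C@H](c1cc(O[Si](C)(C)C(C)(C)C)c3c(c1CC=C(C)C)C=CC(C)(C)O3)C(C=O)=C2 | intermediate
20 | (2R)-3-{[dimethyl(phenyl)silyl]oxymethylidene}chroman (enol ether geometry undefined) | C=CC(C)(C)c1cc2c(cc1O[Si](C)(C)C(C)(C)C)O[C@H](c1cc(O[Si](C)(C)C(C)(C)C)c3c(c1CC=C(C)C)C=CC(C)(C)O3)C(=CO[Si](C)(C)c1ccccc1)C2 | intermediate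
21 | (2S)-2-arylchromane-3-carbaldehyde, bis(TBS) ether (C3 epimers) | C=CC(C)(C)c1cc2c(cc1O[Si](C)(C)C(C)(C)C)O[C@H](c1cc(O[Si](C)(C)C(C)(C)C)c3c(c1CC=C(C)C)C=CC(C)(C)O3)C(C=O)C2 | intermediate
22 | (2S)-kazinol H bis(TBS) ether | C=CC(C)(C)c1cc2c(cc1O[Si](C)(C)C(C)(C)C)O[C@H](c1cc(O[Si](C)(C)C(C)(C)C)c3c(c1CC=C(C)C)C=CC(C)(C)O3)CC2 | intermediate
23 | kazinol H, (2S) | C=CC(C)(C)c1cc2c(cc1O)O[C@H](c1cc(O)c3c(c1CC=C(C)C)C=CC(C)(C)O3)CC2 | target

**Step count**
- Total steps: 14.
- Longest linear sequence: 10 (steps 1–6, then 11–14).

**Steps most likely to fail**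

*Step 11.* The iminium ion of an electron-rich, ortho-substituted enal may form slowly and take up the phenol slowly and reversibly. Conversion could then stall. Facial selectivity at C2 could also be eroded by retro-oxa-Michael addition or by ring opening of the product.
- The fallback sets out from 11 and 17. The same annulation is run without asymmetric induction, using pyrrolidine and benzoic acid in toluene. This smaller amine engages hindered enals more readily and should give the racemic chromene aldehyde F1.
- Preparative chromatography on a polysaccharide chiral stationary phase then delivers 19.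
- The unwanted (2S)-chromene aldehyde F2 is racemised by irradiation through its reversible electrocyclic ring opening and returned to the separation as F1.
- The route is rejoined at 19.

*Step 13.* The secondary alkylrhodium intermediate may undergo β-hydride elimination toward C2 or C4, or may lose the aryloxide from C2. The prenyl double bond may also migrate at the temperature needed.
- The fallback sets out from 21. Pinnick oxidation (NaClO2, NaH2PO4, large excess of 2-methylbut-2-ene) gives the chroman-3-carboxylic acid F3.
- DCC coupling with N-hydroxypyridine-2-thione gives the thiohydroxamate ester F4.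
- Visible-light Barton reductive decarboxylation with excess t-BuSH follows. The thiol traps the C3 radical faster than it can cyclise onto the prenyl group or fragment.
- This gives 22, where the route is rejoined.

*Step 8.* The allylpalladium intermediate may isomerise before reductive elimination and deliver the linear prenyl arene. Oxidative addition to the hindered, electron-rich bromide may be slow, and aqueous base may cause partial loss of silyl groups. The ligand that decides the α/γ outcome would be fixed by a short screen.
- The fallback sets out from 13 and removes the regiochemical question. Palladium-catalysed α-arylation of isobutyraldehyde (bulky ferrocenyl or biaryl phosphine, Cs2CO3, dioxane, 80 °C) gives 2-[2,4-bis(TBS-oxy)phenyl]-2-methylpropanal F5.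
- Wittig methylenation with Ph3P=CH2 converts F5 into 15, where the route is rejoined.

**Further compounds**
F1 | step 11 | racemic 2-aryl-2H-chromene-3-carbaldehyde (racemate of 19) | C=CC(C)(C)c1cc2c(cc1O[Si](C)(C)C(C)(C)C)OC(c1cc(O[Si](C)(C)C(C)(C)C)c3c(c1CC=C(C)C)C=CC(C)(C)O3)C(C=O)=C2
F2 | step 11 | (2S)-2-aryl-2H-chromene-3-carbaldehyde (enantiomer of 19) | C=CC(C)(C)c1cc2c(cc1O[Si](C)(C)C(C)(C)C)O[C@@H](c1cc(O[Si](C)(C)C(C)(C)C)c3c(c1CC=C(C)C)C=CC(C)(C)O3)C(C=O)=C2
F3 | step 13 | (2S)-2-arylchromane-3-carboxylic acid, bis(TBS) ether (C3 epimers) | C=CC(C)(C)c1cc2c(cc1O[Si](C)(C)C(C)(C)C)O[C@H](c1cc(O[Si](C)(C)C(C)(C)C)c3c(c1CC=C(C)C)C=CC(C)(C)O3)C(C(=O)O)C2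
F4 | step 13 | 2-thioxopyridin-1(2H)-yl ester of F3 (Barton ester) | C=CC(C)(C)c1cc2c(cc1O[Si](C)(C)C(C)(C)C)O[C@H](c1cc(O[Si](C)(C)C(C)(C)C)c3c(c1CC=C(C)C)C=CC(C)(C)O3)C(C(=O)ON1C=CC=CC1=S)C2
F5 | step 8 | 2-[2,4-bis(TBS-oxy)phenyl]-2-methylpropanal | O=CC(C)(C)c1ccc(O[Si](C)(C)C(C)(C)C)cc1O[Si](C)(C)C(C)(C)C
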